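The isoflavone is disconnected across ring A at C-4a–C-5 and C-8–C-8a. Ring A shares only the C-4a/C-8a edge with the pyranone ring C and bears a single oxygen, at C-7, meta to O-1; C-5 to C-8 therefore map onto a 1-methoxy-3-silyloxybutadiene. One Diels–Alder addition of that diene to the sulfonyl-bearing double bond of a monocyclic 4-pyranone, followed by loss of methanol and benzenesulfinic acid, should forge both bonds and aromatise ring A with no oxidant near the chromene. The dienophile, 3-(5-methoxy-2,2-dimethylchromen-6-yl)-5-(phenylsulfonyl)-4-pyranone, already holds rings B and C and the pyran ring; it is built from a chromenylacetic ester, methyl phenyl sulfone and an amide acetal.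

Key step: step 7

Assumption (chemistry): compound 5 (alkene geometry, sulfoxide sulfur) and the transient intermediates 13 and 14 are racemic or isomer mixtures of no consequence, since the target has no stereocentre.

Step 1
Reactants: 1 2,4-dihydroxybenzaldehyde; 2 3-methylbut-2-enal
Product: 3 5-hydroxy-2,2-dimethyl-2H-chromene-6-carbaldehyde
Conditions: 2 (2 equiv), pyridine, 140 °C, sealed tube
Reagents that add atoms: none
Why: Base-mediated chromenylation (aldol-type C-alkylation at C-3 of the resorcinol, dehydration to an ortho-quinone methide, 6π oxa-electrocyclisation) should give the angular chromene, because the C-2 hydroxyl is held in a hydrogen bond to the formyl group and the C-4 hydroxyl closes the pyran ring.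

Step 2
Reactants: 3 5-hydroxy-2,2-dimethyl-2H-chromene-6-carbaldehyde
Product: 4 5-methoxy-2,2-dimethyl-2H-chromene-6-carbaldehyde
Conditions: MeI, K2CO3, DMF, 40 °C
Reagents that add atoms: iodomethane (CI)
Why: Williamson O-methylation of the chelated phenol, which the ortho-formyl group makes acidic enough for carbonate, while the aldehyde and the chromene alkene are inert to MeI.

Step 3
Reactants: 4 5-methoxy-2,2-dimethyl-2H-chromene-6-carbaldehyde
Product: 5 5-methoxy-2,2-dimethyl-6-[2-(methylsulfanyl)-2-(methylsulfinyl)ethenyl]-2H-chromene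
Conditions: CH3S(O)CH2SCH3 (1.5 equiv), PhCH2NMe3+ OH− (40% in MeOH, 0.3 equiv), THF, reflux
Reagents that add atoms: methyl (methylsulfanyl)methyl sulfoxide (CS(=O)CSC)
Why: Knoevenagel-type condensation of the doubly sulfur-stabilised carbanion with the non-enolisable aldehyde and dehydration should give the ketene dithioacetal S-oxide, whose alkene geometry and sulfur configuration are irrelevant because both disappear in step 4.

Step 4
Reactants: 5 5-methoxy-2,2-dimethyl-6-[2-(methylsulfanyl)-2-(methylsulfinyl)ethenyl]-2H-chromene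
Product: 6 methyl 2-(5-methoxy-2,2-dimethyl-2H-chromen-6-yl)acetate
Conditions: dry HCl (ca. 1 M) in MeOH, 0 °C → rt
Reagents that add atoms: methanol (CO)
Why: Acid-mediated methanolysis of the ketene dithioacetal S-oxide (protonation at the benzylic carbon, capture of the sulfur-stabilised cation by methanol, Pummerer-type collapse with loss of dimethyl disulfide) is the established second stage of this aldehyde-to-arylacetic-ester homologation, and cold dilute acid should spare the 2,2-dimethylchromene.

Step 5
Reactants: 6 methyl 2-(5-methoxy-2,2-dimethyl-2H-chromen-6-yl)acetate; 7 methyl phenyl sulfone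
Product: 9 1-(5-methoxy-2,2-dimethyl-2H-chromen-6-yl)-3-(phenylsulfonyl)propan-2-one, via lithiated sulfone 8 (not isolated)
Conditions: 7 (2.2 equiv), n-BuLi (2.1 equiv), THF, −78 °C; then 6, −78 → 0 °C; aq. NH4Cl
Reagents that add atoms: none
Why: Claisen-type acylation of the α-sulfonyl carbanion by the ester, in which the second equivalent of carbanion deprotonates the β-keto sulfone as it forms and so blocks over-addition, while the low temperature limits enolisation of the arylacetate.

Step 6
Reactants: 9 1-(5-methoxy-2,2-dimethyl-2H-chromen-6-yl)-3-(phenylsulfonyl)propan-2-one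
Product: 11 3-(5-methoxy-2,2-dimethyl-2H-chromen-6-yl)-5-(phenylsulfonyl)-4H-pyran-4-one, via bis-enaminone 10 (not isolated)
Conditions: Me2NCH(OMe)2 (6 equiv), PhMe, 110 °C; evaporate; 2 M HCl, THF, 0 °C → rt
Reagents that add atoms: N,N-dimethylformamide dimethyl acetal (COC(OC)N(C)C); water (O)
Why: Twofold aminomethylenation of the two activated α-methylenes by the amide acetal, then acid hydrolysis of one enaminone terminus and 6-endo addition–elimination of the resulting enol oxygen at the other with loss of dimethylamine, is the standard construction of 3,5-disubstituted 4-pyranones from 1,3-disubstituted acetones.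

Step 7
Reactants: 11 3-(5-methoxy-2,2-dimethyl-2H-chromen-6-yl)-5-(phenylsulfonyl)-4H-pyran-4-one; 12 (E)-1-methoxy-3-(trimethylsilyloxy)buta-1,3-diene
Product: 16 7-hydroxy-3-(5-methoxy-2,2-dimethyl-2H-chromen-6-yl)-4H-chromen-4-one, via cycloadduct 13 (not isolated), via silyloxycyclohexadiene 14 (not isolated), via aryl silyl ether 15 (not isolated)
Conditions: 12 (3 equiv), PhMe, 100 °C; evaporate; Me3SiOTf, Et3N, CH2Cl2, −78 → 0 °C; DBU, 0 → 40 °C; AcOH, THF–H2O, rt
Reagents that add atoms: none
Why: Proposed new method: the 2-silyloxydiene should add in a normal-demand, asynchronous concerted [4+2] cycloaddition to the C-5=C-6 bond of 11, the only alkene carrying two geminal acceptors (ring carbonyl and sulfone), its nucleophilic CH2 terminus bonding to the oxygen-bearing carbon β to both acceptors (future C-8a) and its methoxy terminus to the sulfonyl carbon (future C-4a), which places the oxygen at C-7 and not C-6, while the aryl-substituted C-2=C-3 bond and the chromene alkene are unactivated; the closest known reactions are Diels–Alder additions of this diene to chromones bearing an acceptor at C-3 and to sulfonyl enones, followed by eliminative aromatisation. Ring A is thus closed intermolecularly by suprafacial formation of C-4a–C-5 and C-8–C-8a, and the three stereocentres of the cis-fused adduct 13 are transient, so 16 has none and no stereocontrol is needed. Because the cis ring fusion holds H-8a syn to the sulfonyl group, and because a free C-7 ketone would let base open ring C by retro-oxa-Michael cleavage of O-1–C-8a, methanol is removed first: Me3SiOTf ionises the allylic C-5 methoxy group with help from the silyl enol ether and Et3N takes H-8, giving 14 with the C-7 oxygen still capped. In 14 the only hydrogen β to sulfur is H-8a, now dienylic, so DBU should remove it in an E1cB-like syn elimination through a cyclohexadienyl anion of the kind that expels sulfinate in nucleophilic aromatic substitution, the gain of ring A aromaticity driving the loss of benzenesulfinate. Mild aqueous acid then cleaves the aryl silyl ether 15 to the C-7 phenol without touching the chromene.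

Step 8
Reactants: 16 7-hydroxy-3-(5-methoxy-2,2-dimethyl-2H-chromen-6-yl)-4H-chromen-4-one
Product: 17 7-methoxy-3-(5-methoxy-2,2-dimethyl-2H-chromen-6-yl)-4H-chromen-4-one
Conditions: MeI, K2CO3, acetone, reflux
Reagents that add atoms: iodomethane (CI)
Why: Williamson etherification of the acidic C-7 phenol (vinylogous to the C-4 carbonyl), the only nucleophilic site left in the molecule.

Compound list
1 | 2,4-dihydroxybenzaldehyde | O=Cc1ccc(O)cc1O | starting material
2 | 3-methylbut-2-enal | CC(C)=CC=O | starting material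
3 | 5-hydroxy-2,2-dimethyl-2H-chromene-6-carbaldehyde | O=Cc1ccc2OC(C)(C)C=Cc2c1O | intermediate
4 | 5-methoxy-2,2-dimethyl-2H-chromene-6-carbaldehyde | O=Cc1ccc2OC(C)(C)C=Cc2c1OC | intermediate
5 | 5-methoxy-2,2-dimethyl-6-[2-(methylsulfanyl)-2-(methylsulfinyl)ethenyl]-2H-chromene (alkene isomers, racemic at sulfur) | CSC(=Cc1ccc2OC(C)(C)C=Cc2c1OC)S(C)=O | intermediate
6 | methyl 2-(5-methoxy-2,2-dimethyl-2H-chromen-6-yl)acetate | COC(=O)Cc1ccc2OC(C)(C)C=Cc2c1OC | intermediate
7 | methyl phenyl sulfone | CS(=O)(=O)c1ccccc1 | starting material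
8 | [(phenylsulfonyl)methyl]lithium (not isolated) | [Li]CS(=O)(=O)c1ccccc1 | intermediate
9 | 1-(5-methoxy-2,2-dimethyl-2H-chromen-6-yl)-3-(phenylsulfonyl)propan-2-one | O=C(Cc1ccc2OC(C)(C)C=Cc2c1OC)CS(=O)(=O)c1ccccc1 | intermediate
10 | 1,5-bis(dimethylamino)-2-(5-methoxy-2,2-dimethyl-2H-chromen-6-yl)-4-(phenylsulfonyl)penta-1,4-dien-3-one (not isolated, alkene isomers) | CN(C)C=C(C(=O)C(=CN(C)C)S(=O)(=O)c1ccccc1)c1ccc2OC(C)(C)C=Cc2c1OC | intermediate
11 | 3-(5-methoxy-2,2-dimethyl-2H-chromen-6-yl)-5-(phenylsulfonyl)-4H-pyran-4-one | O=c1c(-c2ccc3c(c2OC)C=CC(C)(C)O3)cocc1S(=O)(=O)c1ccccc1 | intermediate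
12 | (E)-1-methoxy-3-(trimethylsilyloxy)buta-1,3-diene | CO/C=C/C(=C)O[Si](C)(C)C | starting material
13 | 5-methoxy-3-(5-methoxy-2,2-dimethyl-2H-chromen-6-yl)-4a-(phenylsulfonyl)-7-(trimethylsilyloxy)-4a,5,8,8a-tetrahydro-4H-chromen-4-one (not isolated; racemic, cis ring fusion shown as relative configuration, C-5 epimers) | COC1C=C(O[Si](C)(C)C)C[C@@H]2OC=C(-c3ccc4c(c3OC)C=CC(C)(C)O4)C(=O)[C@]12S(=O)(=O)c1ccccc1 | intermediate
14 | 3-(5-methoxy-2,2-dimethyl-2H-chromen-6-yl)-4a-(phenylsulfonyl)-7-(trimethylsilyloxy)-4a,8a-dihydro-4H-chromen-4-one (not isolated; racemic, cis, relative configuration shown) | C[Si](C)(C)OC1=C[C@@H]2OC=C(-c3ccc4c(c3OC)C=CC(C)(C)O4)C(=O)[C@@]2(C=C1)S(=O)(=O)c1ccccc1 | intermediate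
15 | 3-(5-methoxy-2,2-dimethyl-2H-chromen-6-yl)-7-(trimethylsilyloxy)-4H-chromen-4-one (not isolated) | C[Si](C)(C)Oc1ccc2c(=O)c(-c3ccc4c(c3OC)C=CC(C)(C)O4)coc2c1 | intermediate
16 | 7-hydroxy-3-(5-methoxy-2,2-dimethyl-2H-chromen-6-yl)-4H-chromen-4-one | Oc1ccc2c(=O)c(-c3ccc4c(c3OC)C=CC(C)(C)O4)coc2c1 | intermediate
17 | 7-methoxy-3-(5-methoxy-2,2-dimethyl-2H-chromen-6-yl)-4H-chromen-4-one | COc1ccc2c(=O)c(-c3ccc4c(c3OC)C=CC(C)(C)O4)coc2c1 | target

Total steps: 8. Longest linear sequence: 8 steps (1 → 17).

Steps most likely to fail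

Step 7 (the labelled step). The cycloaddition may be too slow on a dienophile whose double bond is also fed by the ring oxygen, so that diene decomposition wins. In the last stage, premature desilylation followed by opening of ring C, or reluctance of the sulfinate to leave without an anti hydrogen, may divert material. The fallback uses known chemistry only, sets out from 6 and rejoins the route at 17, so step 8 is not needed. Aminolysis of 6 with MeNH(OMe)·HCl and i-PrMgCl gives 2-(5-methoxy-2,2-dimethyl-2H-chromen-6-yl)-N-methoxy-N-methylacetamide F1. Commercial 2-bromo-5-methoxyphenol is protected with MOMCl and i-Pr2NEt as 1-bromo-4-methoxy-2-(methoxymethoxy)benzene F2. Bromine–lithium exchange with n-BuLi in THF at −78 °C gives [4-methoxy-2-(methoxymethoxy)phenyl]lithium F3, to which F1 is added at −78 °C to give 1-[4-methoxy-2-(methoxymethoxy)phenyl]-2-(5-methoxy-2,2-dimethyl-2H-chromen-6-yl)ethan-1-one F4. Heating with Me2NCH(OMe)2 gives 3-(dimethylamino)-1-[4-methoxy-2-(methoxymethoxy)phenyl]-2-(5-methoxy-2,2-dimethyl-2H-chromen-6-yl)prop-2-en-1-one F5. Dilute HCl in MeOH removes the acetal protecting group, and the liberated 3-(dimethylamino)-1-(2-hydroxy-4-methoxyphenyl)-2-(5-methoxy-2,2-dimethyl-2H-chromen-6-yl)prop-2-en-1-one F6 closes ring C by addition–elimination with loss of dimethylamine to give 17.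

Step 5. Deprotonation of the acidic benzylic α-hydrogens of 6 by the sulfonyl carbanion may compete with acylation and return starting ester. The fallback replaces acylation by addition and oxidation, sets out from 6 and rejoins at 9. Reduction with i-Bu2AlH in CH2Cl2 at −78 °C gives 2-(5-methoxy-2,2-dimethyl-2H-chromen-6-yl)acetaldehyde F7, which is used at once. Addition of 8 in THF at −78 °C gives racemic 1-(5-methoxy-2,2-dimethyl-2H-chromen-6-yl)-3-(phenylsulfonyl)propan-2-ol F8, and Dess–Martin oxidation (NaHCO3, CH2Cl2) gives 9.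

Step 4. Long exposure to HCl in methanol may add methanol across the electron-rich chromene double bond, or oligomerise through it, before methanolysis is complete. The fallback is an all-basic one-carbon homologation that sets out from 4 and rejoins at 6. Cl3CCO2Na and Cl3CCO2H in DMF at rt add a trichloromethyl anion to the aldehyde to give racemic 2,2,2-trichloro-1-(5-methoxy-2,2-dimethyl-2H-chromen-6-yl)ethanol F9. NaBH4 and NaOH in t-BuOH at 55 °C (Jocic-type reductive homologation, hydride delivered to the benzylic carbon) give 2-(5-methoxy-2,2-dimethyl-2H-chromen-6-yl)acetic acid F10, and MeI with K2CO3 in DMF gives 6.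

Further compounds
F1 | step 7 | 2-(5-methoxy-2,2-dimethyl-2H-chromen-6-yl)-N-methoxy-N-methylacetamide | CON(C)C(=O)Cc1ccc2OC(C)(C)C=Cc2c1OC
F2 | step 7 | 1-bromo-4-methoxy-2-(methoxymethoxy)benzene | COCOc1cc(OC)ccc1Br
F3 | step 7 | [4-methoxy-2-(methoxymethoxy)phenyl]lithium | [Li]c1ccc(OC)cc1OCOC
F4 | step 7 | 1-[4-methoxy-2-(methoxymethoxy)phenyl]-2-(5-methoxy-2,2-dimethyl-2H-chromen-6-yl)ethan-1-one | COCOc1cc(OC)ccc1C(=O)Cc1ccc2OC(C)(C)C=Cc2c1OC
F5 | step 7 | 3-(dimethylamino)-1-[4-methoxy-2-(methoxymethoxy)phenyl]-2-(5-methoxy-2,2-dimethyl-2H-chromen-6-yl)prop-2-en-1-one | COCOc1cc(OC)ccc1C(=O)C(=CN(C)C)c1ccc2OC(C)(C)C=Cc2c1OC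
F6 | step 7 | 3-(dimethylamino)-1-(2-hydroxy-4-methoxyphenyl)-2-(5-methoxy-2,2-dimethyl-2H-chromen-6-yl)prop-2-en-1-one | CN(C)C=C(C(=O)c1ccc(OC)cc1O)c1ccc2OC(C)(C)C=Cc2c1OC
F7 | step 5 | 2-(5-methoxy-2,2-dimethyl-2H-chromen-6-yl)acetaldehyde | O=CCc1ccc2OC(C)(C)C=Cc2c1OC
F8 | step 5 | 1-(5-methoxy-2,2-dimethyl-2H-chromen-6-yl)-3-(phenylsulfonyl)propan-2-ol (racemic) | OC(Cc1ccc2OC(C)(C)C=Cc2c1OC)CS(=O)(=O)c1ccccc1
F9 | step 4 | 2,2,2-trichloro-1-(5-methoxy-2,2-dimethyl-2H-chromen-6-yl)ethanol (racemic) | OC(c1ccc2OC(C)(C)C=Cc2c1OC)C(Cl)(Cl)Cl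
F10 | step 4 | 2-(5-methoxy-2,2-dimethyl-2H-chromen-6-yl)acetic acid | OC(=O)Cc1ccc2OC(C)(C)C=Cc2c1OC
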